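## The problem

Quercetin 3,4'-bissulfate (16) is a flavonol: a 4-pyranone (ring C) fused to a phloroglucinol-type benzene ring (ring A), with a catechol-type aryl group (ring B) on C2. It has no stereocentre, so the task is to tell five oxygens apart, not to control configuration. O3 and O4' carry sulfate, while O5, O7 and O3' stay free. Sulfate monoesters are very polar and are hydrolysed by acid, so they must be put on near the end, onto a precursor whose only free hydroxyls are 3-OH and 4'-OH. Everything after sulfation must be neutral. The 3'/4' distinction in the catechol is best settled on the ring B building block, where a para formyl group makes O4 the more acidic oxygen. The pyranone is opened at C2 by hard nucleophiles and strong base, and an ether on O5, peri to the C4 carbonyl, is cleaved by acid more easily than the other aryl ethers. The enabling feature is that ring C has O1 bound to C2 next to an oxygenated C3, and that C4a of ring A is flanked by two equivalent oxygens (the future O1 and O5). An open-chain aryl ketone with a C2≡C3 triple bond and three identical ethers on ring A can therefore close ring C through either ortho oxygen and place an exchangeable atom on C3 in the same event.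

## Retrosynthesis

**16 to 15.** The three O–benzyl bonds at O5, O7 and O3' are cut last. Hydrogenolysis is neutral and is the usual final step for benzylated flavonoid sulfates. Methyl ethers would need Lewis acids that destroy sulfates, and acyl groups would not survive the organometallic steps earlier in the route. The forward step must leave the sulfates and the C2=C3 bond untouched.

**15 to 14.** Both O–S bonds are cut together. In diol 14 only 3-OH and 4'-OH are free, so the site selectivity of sulfation is held by the protecting groups and not by the reagent. An excess of a sulfur trioxide–amine complex can then be used without risk.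

**14 to 13 to 10.** The methoxymethyl (MOM) acetal on O4' is cut first (13), then the C3–O bond is traced back to the C3–I bond of iodide 10. MOM is chosen because it is the one group here that dilute acid removes while the benzyl ethers stay, and because it survives K2CO3 in methanol, n-BuLi, a Grignard reagent and peroxide, which a phenolic silyl ether para to an acceptor would not. Carrying the C3 oxygen through the ring closure would need a protecting group of its own. Deriving it from the iodide makes it appear as the only free hydroxyl of 13.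

**10 to 9 (key disconnection).** The O1–C2 and C3–I bonds are cut and a benzyl group is returned to the ring A oxygen, giving ynone 9. The precursor is acyclic, and ring A carries three identical benzyl ethers, so there is no regiochemical question. The neighbouring options are weaker here:
- Oxidative cyclisation of a 2'-hydroxychalcone gives the 3-hydroxyl directly, but with a second ortho oxygen on ring A it tends towards aurones.
- Diketone cyclodehydration needs a mono-deprotected phloroglucinol ketone and delivers C3–H.

The forward step must close 6-endo and must spare two electron-rich arenes and the MOM acetal.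

**9 to 8 to 2 and 6.** After adjusting the oxidation level (ketone 9 from alcohol 8), the C3–C4 bond between carbonyl and alkyne is cut. This gives aldehyde 2 and lithium acetylide 7, made from alkyne 6. It is the convergent junction of two fragments of similar size. Acylating the alkyne with a 2,4,6-trialkoxybenzoyl chloride would save the oxidation, but that acid chloride is hindered and its parent acid decarboxylates easily. The aldehyde comes in one step from 1.

**6 to 5 to 4 to 3, and 2 to 1.** The terminal alkyne carbon of 6 is removed to give aldehyde 5 (Ohira–Bestmann homologation, one step under mild base). Aldehyde 5 comes from 3,4-dihydroxybenzaldehyde 3 by two O-alkylations whose order follows acidity: MOM on the more acidic O4 gives 4, then benzyl on O3. Aldehyde 2 comes from 2,4,6-trihydroxybenzaldehyde 1 by cutting three O–benzyl bonds.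

## Roads not taken

**Alternative 1:** Ring A is built, not bought. The cut removes C8–C8a, C5–C6, C7–C8 and C4a–C5. It leads back to a pyranone that already holds rings C and B, the diazoketone 2-[3-(benzyloxy)-4-(methoxymethoxy)phenyl]-6-(2-diazoacetyl)-3-(methoxymethoxy)-4H-pyran-4-one A2, and to (triisopropylsilyloxy)ethyne A3. A2 would be made from kojic acid A4.

- Forward key step: irradiation of A2 causes a Wolff rearrangement to a ketene, which adds A3 in a [2+2] sense. Heating opens the cyclobutenone, and 6π-electrocyclisation with tautomerisation gives 2-[3-(benzyloxy)-4-(methoxymethoxy)phenyl]-5-hydroxy-3-(methoxymethoxy)-7-(triisopropylsilyloxy)-4H-chromen-4-one A1.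
- Merits: the C3 oxygen comes from A4, so no iodine-to-oxygen exchange is needed. The mechanism fixes the ring A pattern. In A1 one acid step would free exactly O3 and O4'. In these respects this road is better than the chosen one.
- Weak points: A2 needs protection, arylation next to the ring oxygen, oxidation of the hydroxymethyl group and diazoketone formation before the key step. The 4-pyranone chromophore is itself photoactive. A3 is a sensitive reagent. A separate fluoride step is needed for O7. The annulation also builds a ring that the phloroglucinol pool supplies ready-made.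
- Comparison: the chosen plan has an extra exchange step at C3, but it buys ring A, and its key step rests on close precedent.

**Alternative 2:** The cut removes the O–C8a and C4–C4a bonds. It leads to the aryne precursor 3,5-bis(benzyloxy)-2-(trimethylsilyl)phenyl trifluoromethanesulfonate A6 and the acid (Z)-3-[3-(benzyloxy)-4-(methoxymethoxy)phenyl]-2-(methoxymethoxy)prop-2-enoic acid A7.

- Forward key step: CsF releases the aryne from A6. The carboxylate of A7 adds at the aryne carbon remote from the flanking benzyloxy group, and the aryl anion then attacks the ester carbonyl. The net insertion into the C–O bond gives (Z)-1-[2,4-bis(benzyloxy)-6-hydroxyphenyl]-3-[3-(benzyloxy)-4-(methoxymethoxy)phenyl]-2-(methoxymethoxy)prop-2-en-1-one A5.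
- Merits: two bonds to ring A form under mild fluoride conditions. The C3 oxygen is present from the start. The ortho phenol is freed without a deprotection. Both MOM groups would later fall in one step. On protecting-group economy at the end this road is at least as good as the chosen one.
- Weak points: A6 takes several steps to make. Protonation of the aryl anion competes with acyl transfer and would stop at the aryl ester. A5 is an open chalcone: after oxa-Michael closure the C2–C3 bond is saturated, so a dehydrogenation must follow, typically under hot oxidising conditions that are hard on MOM and benzyl ethers.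
- Comparison: the chosen plan needs the iodide-to-hydroxyl exchange, but it closes ring C at the correct oxidation level in the key step and uses a commercial ring A.

**Alternative 3:** The cut removes C4–C4a and C3–C4, with carbon monoxide A11 as C4. The other partners are 1,3,5-tris(benzyloxy)-2-iodobenzene A9 and the ketone 1-[3-(benzyloxy)-4-(methoxymethoxy)phenyl]-2-(methoxymethoxy)ethan-1-one A10.

- Forward key step: Pd(OAc)2 (divalent palladium, reduced in situ to zerovalent palladium) with a bisphosphine effects oxidative addition to A9, insertion of A11 and coupling of the acyl-palladium with the enolate of A10. The product is 1-[3-(benzyloxy)-4-(methoxymethoxy)phenyl]-2-(methoxymethoxy)-3-[2,4,6-tris(benzyloxy)phenyl]propane-1,3-dione A8 (racemic, labile centre).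
- Merits: three components are joined in one step, the C3 oxygen is in place, and the diketone is at the oxidation level of a flavonol. On convergence this road is better than the chosen one.
- Weak points: the C–I bond of A9 lies between two benzyloxy groups on an electron-rich ring. Enolates of α-alkoxy ketones are little tested in this coupling. A8 is more acidic than A10 and consumes base. No ring closes: one ortho benzyl ether must then be removed selectively and the ring closed by acid-mediated dehydration, which also attacks the MOM groups.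
- Comparison: the chosen plan has a longer linear sequence, but its ring closure removes the ortho benzyl group as part of the same event and leaves the MOM group in place.

Key step: step 7

Assumption: sulfate monoesters are written in the hydrogen sulfate form in which the target is drawn. In practice 15 and 16 would be handled as pyridinium or potassium salts, and 16 would be brought to the acid form on a cation-exchange resin.

## Route

Step 1
Reactants: 1 2,4,6-trihydroxybenzaldehyde
Product: 2 2,4,6-tris(benzyloxy)benzaldehyde
Conditions: BnBr (3.6 equiv), K2CO3, DMF, rt → 60 °C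
Reagents that add atoms: benzyl bromide, BrCc1ccccc1
Why: Williamson ether synthesis on all three phenols; the formyl group lowers the C-nucleophilicity of the ring, and excess bromide with gentle heating should also alkylate the two hydrogen-bonded ortho hydroxyls.

Step 2
Reactants: 3 3,4-dihydroxybenzaldehyde
Product: 4 3-hydroxy-4-(methoxymethoxy)benzaldehyde
Conditions: MOMCl (1.05 equiv), K2CO3 (1.1 equiv), acetone, 0 °C → rt
Reagents that add atoms: chloromethyl methyl ether, COCCl
Why: Regioselective Williamson alkylation; the 4-hydroxyl is para to the formyl group and is the more acidic, so one equivalent of weak base forms and alkylates its phenoxide preferentially.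

Step 3
Reactants: 4 3-hydroxy-4-(methoxymethoxy)benzaldehyde
Product: 5 3-(benzyloxy)-4-(methoxymethoxy)benzaldehyde
Conditions: BnBr (1.2 equiv), K2CO3, DMF, rt
Reagents that add atoms: benzyl bromide, BrCc1ccccc1
Why: Williamson ether synthesis on the one remaining phenol; the MOM acetal is stable to base.

Step 4
Reactants: 5 3-(benzyloxy)-4-(methoxymethoxy)benzaldehyde
Product: 6 2-(benzyloxy)-4-ethynyl-1-(methoxymethoxy)benzene
Conditions: dimethyl (1-diazo-2-oxopropyl)phosphonate (1.3 equiv), K2CO3 (2 equiv), MeOH, 0 °C → rt
Reagents that add atoms: dimethyl (1-diazo-2-oxopropyl)phosphonate, COP(=O)(OC)C(=[N+]=[N-])C(C)=O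
Why: Ohira–Bestmann homologation (Seyferth–Gilbert type): methanolysis releases the diazomethylphosphonate anion, which olefinates the aldehyde; loss of N2 and a 1,2-shift give the terminal alkyne under conditions that both ethers tolerate.

Step 5
Reactants: 6 2-(benzyloxy)-4-ethynyl-1-(methoxymethoxy)benzene; 2 2,4,6-tris(benzyloxy)benzaldehyde
Product: 8 (±)-3-[3-(benzyloxy)-4-(methoxymethoxy)phenyl]-1-[2,4,6-tris(benzyloxy)phenyl]prop-2-yn-1-ol, via lithium acetylide 7 (not isolated)
Conditions: 6 (1.2 equiv), n-BuLi (1.15 equiv), THF, −78 °C; then 2, −78 → 0 °C; then H2O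
Reagents that add atoms: none
Why: Deprotonation of the terminal alkyne and 1,2-addition of the slim acetylide to the hindered aldehyde; the new carbinol centre is racemic and is removed in the next step, and a neutral quench is used because the alcohol ionises easily.

Step 6
Reactants: 8 (±)-3-[3-(benzyloxy)-4-(methoxymethoxy)phenyl]-1-[2,4,6-tris(benzyloxy)phenyl]prop-2-yn-1-ol
Product: 9 3-[3-(benzyloxy)-4-(methoxymethoxy)phenyl]-1-[2,4,6-tris(benzyloxy)phenyl]prop-2-yn-1-one
Conditions: activated MnO2 (excess), CH2Cl2, rt
Reagents that add atoms: none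
Why: Heterogeneous MnO2 oxidation of a benzylic and propargylic alcohol to the ynone under neutral conditions, which spares the acid-sensitive carbinol and the ethers.

Step 7
Reactants: 9 3-[3-(benzyloxy)-4-(methoxymethoxy)phenyl]-1-[2,4,6-tris(benzyloxy)phenyl]prop-2-yn-1-one
Product: 10 5,7-bis(benzyloxy)-2-[3-(benzyloxy)-4-(methoxymethoxy)phenyl]-3-iodo-4H-chromen-4-one
Conditions: ICl (1.2 equiv, added slowly as a CH2Cl2 solution), CH2Cl2, −78 °C, dark; then aq Na2S2O3
Reagents that add atoms: iodine monochloride, ClI
Why: ICl delivers an iodine cation to the ynone triple bond, and the iodonium ion, polarised towards C2 by the para-oxygenated ring B, is opened by one ortho benzyloxy oxygen of ring A, which forms the O1–C2 bond and closes ring C in the 6-endo-dig mode. The resulting O-benzyl oxonium ion loses its benzyl group to chloride as benzyl chloride, so ring closure, dealkylation and placing of the C3 iodide occur in one operation. The closest known reaction type is the ICl-induced cyclisation of ortho-methoxyaryl alkynyl ketones to 3-iodochromones, and a benzyl group should leave the oxonium ion more easily than a methyl group. No stereocentre is formed. The selectivity needed is 6-endo closure to the chromone over 5-exo closure to an aurone-type product; it is secured by the ynone polarisation, which puts the positive charge on the carbon remote from the carbonyl, and by the donor aryl group on that carbon. The two ortho benzyloxy groups are equivalent, so ring A poses no regiochemical choice. Chemoselectivity against iodination of the two electron-rich arenes and against loss of the MOM group rests on low temperature, slow addition of little more than one equivalent of ICl and a reductive quench.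

Step 8
Reactants: 10 5,7-bis(benzyloxy)-2-[3-(benzyloxy)-4-(methoxymethoxy)phenyl]-3-iodo-4H-chromen-4-one
Product: 13 5,7-bis(benzyloxy)-2-[3-(benzyloxy)-4-(methoxymethoxy)phenyl]-3-hydroxy-4H-chromen-4-one, via alkenylmagnesium chloride 11 (not isolated), via dimethyl boronate 12 (not isolated)
Conditions: iPrMgCl·LiCl (1.1 equiv), THF, −40 °C; B(OMe)3 (2 equiv), −40 → 0 °C; then 30% H2O2, aq NaHCO3, 0 °C → rt
Reagents that add atoms: hydrogen peroxide, OO
Why: Iodine–magnesium exchange is fast on an iodoalkene next to a carbonyl group and gives 11, which is kept cold so that it neither adds to the pyranone nor expels the ring oxygen. Trapping as the boronate and peroxide oxidation (1,2-shift from boron to oxygen) give the enol, which is the flavonol; benzyl and MOM ethers are inert to all three reagents.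

Step 9
Reactants: 13 5,7-bis(benzyloxy)-2-[3-(benzyloxy)-4-(methoxymethoxy)phenyl]-3-hydroxy-4H-chromen-4-one
Product: 14 5,7-bis(benzyloxy)-2-[3-(benzyloxy)-4-hydroxyphenyl]-3-hydroxy-4H-chromen-4-one
Conditions: 2 M HCl, MeOH/THF, rt → 40 °C
Reagents that add atoms: none
Why: Acid-catalysed acetal exchange with methanol cleaves the MOM ether and frees the 4'-phenol; dilute acid at this temperature should leave the benzyl ethers in place, including the more labile one on O5.

Step 10
Reactants: 14 5,7-bis(benzyloxy)-2-[3-(benzyloxy)-4-hydroxyphenyl]-3-hydroxy-4H-chromen-4-one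
Product: 15 5,7-bis(benzyloxy)-2-[3-(benzyloxy)-4-(sulfooxy)phenyl]-4-oxo-4H-chromen-3-yl hydrogen sulfate
Conditions: SO3·pyridine (8 equiv), pyridine, rt → 50 °C
Reagents that add atoms: sulfur trioxide–pyridine complex, [O-]S(=O)(=O)[n+]1ccccc1
Why: O-Sulfation of the phenol and the enolic 3-hydroxyl by a sulfur trioxide–amine complex; 14 has no other free hydroxyl, so excess reagent and warming can drive the hydrogen-bonded 3-OH to completion without a selectivity problem.

Step 11
Reactants: 15 5,7-bis(benzyloxy)-2-[3-(benzyloxy)-4-(sulfooxy)phenyl]-4-oxo-4H-chromen-3-yl hydrogen sulfate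
Product: 16 quercetin 3,4'-bissulfate (5,7-dihydroxy-2-[3-hydroxy-4-(sulfooxy)phenyl]-4-oxo-4H-chromen-3-yl hydrogen sulfate)
Conditions: H2 (1 atm), 10% Pd/C, MeOH/THF, rt; then sulfonic acid cation-exchange resin (H+ form), 0 °C, freeze-drying
Reagents that add atoms: none
Why: Catalytic hydrogenolysis of the three benzyl ethers under neutral conditions, a standard last step for benzylated flavonoid sulfates; the sulfate esters and the C2=C3 bond of the pyranone are not reduced at 1 atm and rt.

## Compound list

1 | 2,4,6-trihydroxybenzaldehyde | O=Cc1c(O)cc(O)cc1O | starting material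
2 | 2,4,6-tris(benzyloxy)benzaldehyde | O=Cc1c(OCc2ccccc2)cc(OCc2ccccc2)cc1OCc1ccccc1 | intermediate
3 | 3,4-dihydroxybenzaldehyde | O=Cc1ccc(O)c(O)c1 | starting material
4 | 3-hydroxy-4-(methoxymethoxy)benzaldehyde | O=Cc1ccc(OCOC)c(O)c1 | intermediate
5 | 3-(benzyloxy)-4-(methoxymethoxy)benzaldehyde | O=Cc1ccc(OCOC)c(OCc2ccccc2)c1 | intermediate
6 | 2-(benzyloxy)-4-ethynyl-1-(methoxymethoxy)benzene | C#Cc1ccc(OCOC)c(OCc2ccccc2)c1 | intermediate
7 | lithium acetylide of 6, {[3-(benzyloxy)-4-(methoxymethoxy)phenyl]ethynyl}lithium | [Li]C#Cc1ccc(OCOC)c(OCc2ccccc2)c1 | intermediate (not isolated)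
8 | (±)-3-[3-(benzyloxy)-4-(methoxymethoxy)phenyl]-1-[2,4,6-tris(benzyloxy)phenyl]prop-2-yn-1-ol | OC(C#Cc1ccc(OCOC)c(OCc2ccccc2)c1)c1c(OCc2ccccc2)cc(OCc2ccccc2)cc1OCc1ccccc1 | intermediate
9 | 3-[3-(benzyloxy)-4-(methoxymethoxy)phenyl]-1-[2,4,6-tris(benzyloxy)phenyl]prop-2-yn-1-one | O=C(C#Cc1ccc(OCOC)c(OCc2ccccc2)c1)c1c(OCc2ccccc2)cc(OCc2ccccc2)cc1OCc1ccccc1 | intermediate
10 | 5,7-bis(benzyloxy)-2-[3-(benzyloxy)-4-(methoxymethoxy)phenyl]-3-iodo-4H-chromen-4-one | O=c1c(I)c(-c2ccc(OCOC)c(OCc3ccccc3)c2)oc2cc(OCc3ccccc3)cc(OCc3ccccc3)c12 | intermediate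
11 | {5,7-bis(benzyloxy)-2-[3-(benzyloxy)-4-(methoxymethoxy)phenyl]-4-oxo-4H-chromen-3-yl}magnesium chloride (LiCl complex) | O=c1c([Mg]Cl)c(-c2ccc(OCOC)c(OCc3ccccc3)c2)oc2cc(OCc3ccccc3)cc(OCc3ccccc3)c12 | intermediate (not isolated)
12 | dimethyl {5,7-bis(benzyloxy)-2-[3-(benzyloxy)-4-(methoxymethoxy)phenyl]-4-oxo-4H-chromen-3-yl}boronate | COB(OC)c1c(-c2ccc(OCOC)c(OCc3ccccc3)c2)oc2cc(OCc3ccccc3)cc(OCc3ccccc3)c2c1=O | intermediate (not isolated)
13 | 5,7-bis(benzyloxy)-2-[3-(benzyloxy)-4-(methoxymethoxy)phenyl]-3-hydroxy-4H-chromen-4-one | O=c1c(O)c(-c2ccc(OCOC)c(OCc3ccccc3)c2)oc2cc(OCc3ccccc3)cc(OCc3ccccc3)c12 | intermediate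
14 | 5,7-bis(benzyloxy)-2-[3-(benzyloxy)-4-hydroxyphenyl]-3-hydroxy-4H-chromen-4-one | O=c1c(O)c(-c2ccc(O)c(OCc3ccccc3)c2)oc2cc(OCc3ccccc3)cc(OCc3ccccc3)c12 | intermediate
15 | 5,7-bis(benzyloxy)-2-[3-(benzyloxy)-4-(sulfooxy)phenyl]-4-oxo-4H-chromen-3-yl hydrogen sulfate | O=c1c(OS(=O)(=O)O)c(-c2ccc(OS(=O)(=O)O)c(OCc3ccccc3)c2)oc2cc(OCc3ccccc3)cc(OCc3ccccc3)c12 | intermediate
16 | quercetin 3,4'-bissulfate | O=c1c(OS(=O)(=O)O)c(-c2ccc(OS(=O)(=O)O)c(O)c2)oc2cc(O)cc(O)c12 | target

## Step count and least certain steps

Total step count: 11. Longest linear sequence: 10 steps (from 3 through steps 2, 3, 4, 5, 6, 7, 8, 9, 10 and 11 to 16).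

**Step 7 (key step).**
- Risk: iodination of ring A or ring B could compete with activation of the alkyne, because both arenes carry two or three oxygen donors. Traces of HCl could remove the MOM group. Part of the material could close 5-exo.
- Fallback: the electrophilic closure is replaced by a conjugate one that forms the same O1–C2 bond. It sets out from aldehyde 2.
  - Chelation-controlled removal of one ortho benzyl group with MgBr2·OEt2 gives 2,4-bis(benzyloxy)-6-hydroxybenzaldehyde F1.
  - The phenoxide of F1 takes up acetylide 7 (two equivalents) to give the diol 3,5-bis(benzyloxy)-2-{3-[3-(benzyloxy)-4-(methoxymethoxy)phenyl]-1-hydroxyprop-2-yn-1-yl}phenol F2 (racemic).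
  - MnO2 gives the hydroxy ynone 1-[2,4-bis(benzyloxy)-6-hydroxyphenyl]-3-[3-(benzyloxy)-4-(methoxymethoxy)phenyl]prop-2-yn-1-one F3.
  - Et2NH in ethanol effects conjugate addition and 6-endo closure to the flavone 5,7-bis(benzyloxy)-2-[3-(benzyloxy)-4-(methoxymethoxy)phenyl]-4H-chromen-4-one F4.
  - Dimethyldioxirane epoxidises C2=C3 to 5,7-bis(benzyloxy)-2-[3-(benzyloxy)-4-(methoxymethoxy)phenyl]-2,3-epoxy-2,3-dihydro-4H-chromen-4-one F5 (racemic).
  - A trace of TsOH opens the epoxide to the flavonol, and the route is rejoined at 13.

**Step 8.**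
- Risk: the alkenylmagnesium species 11 may be protonated, may add to a second molecule at the pyranone, or may expel the ring oxygen with opening of ring C. The boronate 12 may lose boron before it is oxidised. Each path returns the 3-unsubstituted flavone or open-chain material.
- Fallback: sets out from 10. Palladium-catalysed Miyaura borylation (bis(pinacolato)diboron, PdCl2(dppf), KOAc, dioxane) avoids the magnesium species and gives 5,7-bis(benzyloxy)-2-[3-(benzyloxy)-4-(methoxymethoxy)phenyl]-3-(4,4,5,5-tetramethyl-1,3,2-dioxaborolan-2-yl)-4H-chromen-4-one F6. Oxidation with NaBO3·4H2O in aqueous THF returns to the route at 13.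

**Step 9.**
- Risk: the benzyl ether on O5 is activated by chelation to the C4 carbonyl and may be lost together with the MOM group, giving a mixture.
- Fallback: sets out from 13 and makes that loss deliberate. Concentrated HCl in acetic acid removes both groups and gives 7-(benzyloxy)-2-[3-(benzyloxy)-4-hydroxyphenyl]-3,5-dihydroxy-4H-chromen-4-one F7. The 5-hydroxyl is locked in a hydrogen bond to the carbonyl and is the least reactive hydroxyl of a flavonoid, so SO3·pyridine should sulfate only O3 and O4', giving 7-(benzyloxy)-2-[3-(benzyloxy)-4-(sulfooxy)phenyl]-5-hydroxy-4-oxo-4H-chromen-3-yl hydrogen sulfate F8. Hydrogenolysis as in step 11 then rejoins the route at 16.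

**Step 10.**
- Risk: sulfation of the hindered, hydrogen-bonded 3-hydroxyl may stay incomplete. The dianionic product may lose sulfate by acid-catalysed hydrolysis during isolation, and it cannot be purified on silica.
- Fallback: sets out from 14 and uses a protected sulfate. 2,2,2-Trichloroethyl chlorosulfate with Et3N and DMAP gives the neutral, chromatographable diester 5,7-bis(benzyloxy)-2-{3-(benzyloxy)-4-[(2,2,2-trichloroethoxy)sulfonyloxy]phenyl}-4-oxo-4H-chromen-3-yl 2,2,2-trichloroethyl sulfate F9. Pd/C with HCO2NH4 in methanol then removes the trichloroethyl groups by reductive fragmentation and the benzyl ethers by transfer hydrogenolysis in one operation, so this fallback also replaces step 11 and comes back at 16.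

## Further compounds

F1 | step 7 | 2,4-bis(benzyloxy)-6-hydroxybenzaldehyde | O=Cc1c(O)cc(OCc2ccccc2)cc1OCc1ccccc1
F2 | step 7 | 3,5-bis(benzyloxy)-2-{3-[3-(benzyloxy)-4-(methoxymethoxy)phenyl]-1-hydroxyprop-2-yn-1-yl}phenol (racemic) | OC(C#Cc1ccc(OCOC)c(OCc2ccccc2)c1)c1c(O)cc(OCc2ccccc2)cc1OCc1ccccc1
F3 | step 7 | 1-[2,4-bis(benzyloxy)-6-hydroxyphenyl]-3-[3-(benzyloxy)-4-(methoxymethoxy)phenyl]prop-2-yn-1-one | O=C(C#Cc1ccc(OCOC)c(OCc2ccccc2)c1)c1c(O)cc(OCc2ccccc2)cc1OCc1ccccc1
F4 | step 7 | 5,7-bis(benzyloxy)-2-[3-(benzyloxy)-4-(methoxymethoxy)phenyl]-4H-chromen-4-one | O=c1cc(-c2ccc(OCOC)c(OCc3ccccc3)c2)oc2cc(OCc3ccccc3)cc(OCc3ccccc3)c12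
F5 | step 7 | 5,7-bis(benzyloxy)-2-[3-(benzyloxy)-4-(methoxymethoxy)phenyl]-2,3-epoxy-2,3-dihydro-4H-chromen-4-one (racemic) | O=C1c2c(OCc3ccccc3)cc(OCc3ccccc3)cc2OC2(c3ccc(OCOC)c(OCc4ccccc4)c3)OC12
F6 | step 8 | 5,7-bis(benzyloxy)-2-[3-(benzyloxy)-4-(methoxymethoxy)phenyl]-3-(4,4,5,5-tetramethyl-1,3,2-dioxaborolan-2-yl)-4H-chromen-4-one | CC1(C)OB(OC1(C)C)c1c(-c2ccc(OCOC)c(OCc3ccccc3)c2)oc2cc(OCc3ccccc3)cc(OCc3ccccc3)c2c1=O
F7 | step 9 | 7-(benzyloxy)-2-[3-(benzyloxy)-4-hydroxyphenyl]-3,5-dihydroxy-4H-chromen-4-one | O=c1c(O)c(-c2ccc(O)c(OCc3ccccc3)c2)oc2cc(OCc3ccccc3)cc(O)c12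
F8 | step 9 | 7-(benzyloxy)-2-[3-(benzyloxy)-4-(sulfooxy)phenyl]-5-hydroxy-4-oxo-4H-chromen-3-yl hydrogen sulfate | O=c1c(OS(=O)(=O)O)c(-c2ccc(OS(=O)(=O)O)c(OCc3ccccc3)c2)oc2cc(OCc3ccccc3)cc(O)c12
F9 | step 10 | 5,7-bis(benzyloxy)-2-{3-(benzyloxy)-4-[(2,2,2-trichloroethoxy)sulfonyloxy]phenyl}-4-oxo-4H-chromen-3-yl 2,2,2-trichloroethyl sulfate | O=c1c(OS(=O)(=O)OCC(Cl)(Cl)Cl)c(-c2ccc(OS(=O)(=O)OCC(Cl)(Cl)Cl)c(OCc3ccccc3)c2)oc2cc(OCc3ccccc3)cc(OCc3ccccc3)c12
A1 | alternative 1 | 2-[3-(benzyloxy)-4-(methoxymethoxy)phenyl]-5-hydroxy-3-(methoxymethoxy)-7-(triisopropylsilyloxy)-4H-chromen-4-one | O=c1c(OCOC)c(-c2ccc(OCOC)c(OCc3ccccc3)c2)oc2cc(O[Si](C(C)C)(C(C)C)C(C)C)cc(O)c12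
A2 | alternative 1 | 2-[3-(benzyloxy)-4-(methoxymethoxy)phenyl]-6-(2-diazoacetyl)-3-(methoxymethoxy)-4H-pyran-4-one | [N-]=[N+]=CC(=O)c1cc(=O)c(OCOC)c(-c2ccc(OCOC)c(OCc3ccccc3)c2)o1
A3 | alternative 1 | (triisopropylsilyloxy)ethyne | C#CO[Si](C(C)C)(C(C)C)C(C)C
A4 | alternative 1 | kojic acid (5-hydroxy-2-(hydroxymethyl)-4H-pyran-4-one) | OCc1cc(=O)c(O)co1
A5 | alternative 2 | (Z)-1-[2,4-bis(benzyloxy)-6-hydroxyphenyl]-3-[3-(benzyloxy)-4-(methoxymethoxy)phenyl]-2-(methoxymethoxy)prop-2-en-1-one | COCO/C(=C\c1ccc(OCOC)c(OCc2ccccc2)c1)C(=O)c1c(O)cc(OCc2ccccc2)cc1OCc1ccccc1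
A6 | alternative 2 | 3,5-bis(benzyloxy)-2-(trimethylsilyl)phenyl trifluoromethanesulfonate | C[Si](C)(C)c1c(OS(=O)(=O)C(F)(F)F)cc(OCc2ccccc2)cc1OCc1ccccc1
A7 | alternative 2 | (Z)-3-[3-(benzyloxy)-4-(methoxymethoxy)phenyl]-2-(methoxymethoxy)prop-2-enoic acid | COCO/C(=C\c1ccc(OCOC)c(OCc2ccccc2)c1)C(=O)O
A8 | alternative 3 | 1-[3-(benzyloxy)-4-(methoxymethoxy)phenyl]-2-(methoxymethoxy)-3-[2,4,6-tris(benzyloxy)phenyl]propane-1,3-dione (racemic) | O=C(C(OCOC)C(=O)c1ccc(OCOC)c(OCc2ccccc2)c1)c1c(OCc2ccccc2)cc(OCc2ccccc2)cc1OCc1ccccc1
A9 | alternative 3 | 1,3,5-tris(benzyloxy)-2-iodobenzene | Ic1c(OCc2ccccc2)cc(OCc2ccccc2)cc1OCc1ccccc1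
A10 | alternative 3 | 1-[3-(benzyloxy)-4-(methoxymethoxy)phenyl]-2-(methoxymethoxy)ethan-1-one | COCOCC(=O)c1ccc(OCOC)c(OCc2ccccc2)c1
A11 | alternative 3 | carbon monoxide | [C-]#[O+]
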